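**Retrosynthetic overview**

1. The target is traced back to its 8'-trimethylsilyl, 7-O-benzyl derivative 24 (primed locants are those of the chroman), so the end game is an ipso-protodesilylation and a hydrogenolysis.
2. The strategy rests on the chroman benzene ring C4a'–C5'–C6'–C7'–C8'–C8a'. It carries four neighbouring substituents (O1' on C8a', C4' on C4a', OMe on C5', coumarin C3 on C6'), and the pyran atoms O1'–C2'–C3'–C4' can serve as a four-atom tether between C8a' and C4a'.
3. Key disconnection: C4a'–C8a', C5'–C6' and C7'–C8', by a rhodium-catalysed [2+2+2] alkyne cycloaddition of the alkynyl-ether diyne 14 with 3-ethynylcoumarin 23. It closes the benzene and pyran rings in one step.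
4. Ring order: the coumarin pyranone ring is made first (bromo-Wittig lactonisation, then Sonogashira coupling); the chroman benzene and pyran rings are made last and together.
5. Diyne 14 comes from 3-methylbutane-1,3-diol by iodination, methoxyacetylide alkylation and a trichloroethylene-based alkynyl ether synthesis.

Key step: step 11

Assumption: the target has no stereocentre and its aryl–coumarin bond rotates freely, so stereocontrol is not an issue; the six numbered starting materials are taken as purchasable.

**Route**

Step 1
Reactants: 1 3-methylbutane-1,3-diol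
Product: 2 4-iodo-2-methylbutan-2-ol
Conditions: PPh3, I2, imidazole, CH2Cl2, 0 °C
Reagents that add atoms: iodine, II
Why: Appel-type iodination activates the primary hydroxyl as its alkoxyphosphonium salt, which iodide displaces by SN2, while the hindered tertiary hydroxyl should stay untouched at 0 °C.

Step 2
Reactants: 2 4-iodo-2-methylbutan-2-ol
Product: 3 triethyl[(4-iodo-2-methylbutan-2-yl)oxy]silane
Conditions: TESOTf, 2,6-lutidine, CH2Cl2, −78 to 0 °C
Reagents that add atoms: triethylsilyl trifluoromethanesulfonate, CC[Si](CC)(CC)OS(=O)(=O)C(F)(F)F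
Why: A silyl triflate with a hindered pyridine base silylates even a tertiary alcohol, and the silyl ether keeps an alkoxide from quenching the acetylide or closing an oxetane in the next step.

Step 3
Reactants: 3 triethyl[(4-iodo-2-methylbutan-2-yl)oxy]silane; 4 chloroacetaldehyde dimethyl acetal (2-chloro-1,1-dimethoxyethane)
Product: 6 triethyl[(6-methoxy-2-methylhex-5-yn-2-yl)oxy]silane, via sodium methoxyacetylide 5 (not isolated)
Conditions: 4 (1.5 equiv), NaNH2 (3 equiv per 4), liq. NH3, −40 °C; then 3 in THF, −33 °C
Reagents that add atoms: none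
Why: Arens-type alkoxyacetylide chemistry: NaNH2 eliminates methanol and HCl from the chloroacetal and deprotonates the methoxyethyne formed, and the sodium acetylide should displace the primary iodide by SN2 to give the 1-methoxy-1-alkyne.

Step 4
Reactants: 6 triethyl[(6-methoxy-2-methylhex-5-yn-2-yl)oxy]silane
Product: 7 6-methoxy-2-methylhex-5-yn-2-ol
Conditions: TBAF, THF, 0 °C to rt
Reagents that add atoms: none
Why: Fluoride cleaves the Si–O bond of the triethylsilyl ether under basic conditions that the acid-sensitive methoxyalkyne tolerates.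

Step 5
Reactants: 7 6-methoxy-2-methylhex-5-yn-2-ol; 8 trichloroethylene
Product: 11 5-{[(E)-1,2-dichloroethenyl]oxy}-1-methoxy-5-methylhex-1-yne, via potassium alkoxide 9 (not isolated), via dichloroacetylene 10 (not isolated)
Conditions: KH, THF, 0 °C; then 8, rt
Reagents that add atoms: none
Why: Greene-type alkynyl ether synthesis: the potassium alkoxide dehydrochlorinates trichloroethylene to dichloroacetylene and adds to it in anti fashion, which should give the E-dichlorovinyl ether as it does with other hindered alcohols.

Step 6
Reactants: 11 5-{[(E)-1,2-dichloroethenyl]oxy}-1-methoxy-5-methylhex-1-yne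
Product: 14 {[(6-methoxy-2-methylhex-5-yn-2-yl)oxy]ethynyl}trimethylsilane, via chloroalkynyl ether 12 (not isolated), via lithium alkynyl ether 13 (not isolated)
Conditions: n-BuLi (2.3 equiv), THF, −78 to −40 °C; then TMSCl, −78 to 0 °C
Reagents that add atoms: chlorotrimethylsilane, C[Si](C)(C)Cl
Why: Second half of the Greene sequence: n-BuLi eliminates HCl, a second equivalent exchanges chlorine for lithium, and the lithium alkynyl ether is silylated on carbon, all below 0 °C because a tertiary alkyl alkynyl ether loses alkene by a retro-ene reaction when warmed.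

Step 7
Reactants: 15 2,4-dihydroxy-6-methoxybenzaldehyde
Product: 16 4-(benzyloxy)-2-hydroxy-6-methoxybenzaldehyde
Conditions: BnBr (1.05 equiv), NaHCO3, MeCN, 70 °C
Reagents that add atoms: benzyl bromide, BrCc1ccccc1
Why: Williamson etherification with a weak base should be selective for the 4-hydroxyl, because the 2-hydroxyl is held in a hydrogen bond to the aldehyde and is far less nucleophilic.

Step 8
Reactants: 16 4-(benzyloxy)-2-hydroxy-6-methoxybenzaldehyde; 17 ethyl (triphenylphosphoranylidene)acetate
Product: 20 7-(benzyloxy)-3-bromo-5-methoxy-2H-chromen-2-one, via bromo ylide 18 (not isolated), via bromoacrylate ester 19 (not isolated)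
Conditions: 17, NBS, CH2Cl2, −20 °C; solvent exchange; then 16, PhNEt2, 180 °C
Reagents that add atoms: N-bromosuccinimide, O=C1CCC(=O)N1Br
Why: One-pot ylide bromination, Wittig olefination and lactonisation: NBS is consumed by the ylide before the aldehyde is added, the α-bromo ylide olefinates the salicylaldehyde, and in hot N,N-diethylaniline the acrylate isomers should interconvert so that the E isomer closes to the lactone with loss of ethanol, which places bromine at C3 without exposing the electron-rich ring to electrophilic bromine.

Step 9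
Reactants: 20 7-(benzyloxy)-3-bromo-5-methoxy-2H-chromen-2-one; 21 ethynyltrimethylsilane
Product: 22 7-(benzyloxy)-5-methoxy-3-[(trimethylsilyl)ethynyl]-2H-chromen-2-one
Conditions: Pd(PPh3)2Cl2 (divalent palladium), CuI, Et3N, THF, 45 °C
Reagents that add atoms: none
Why: Sonogashira coupling of a vinylic bromide α to the lactone carbonyl, a substrate class that adds readily to the zerovalent palladium formed in situ.

Step 10
Reactants: 22 7-(benzyloxy)-5-methoxy-3-[(trimethylsilyl)ethynyl]-2H-chromen-2-one
Product: 23 7-(benzyloxy)-3-ethynyl-5-methoxy-2H-chromen-2-one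
Conditions: TBAF, AcOH, THF, 0 °C
Reagents that add atoms: none
Why: Fluoride-induced protodesilylation of the alkynylsilane, buffered with acetic acid so that no strongly basic species opens or adds to the coumarin.

Step 11
Reactants: 14 {[(6-methoxy-2-methylhex-5-yn-2-yl)oxy]ethynyl}trimethylsilane; 23 7-(benzyloxy)-3-ethynyl-5-methoxy-2H-chromen-2-one
Product: 24 7-(benzyloxy)-5-methoxy-3-[5-methoxy-2,2-dimethyl-8-(trimethylsilyl)chroman-6-yl]-2H-chromen-2-one
Conditions: [Rh(cod)2]BF4 (10 mol%), rac-BINAP (10 mol%), H2 then Ar, CH2Cl2, 20 °C; 14 (1.2 equiv), slow addition of 23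
Reagents that add atoms: none
Why: Proposed new method: the cationic monovalent rhodium–BINAP fragment should bind both alkynes of 14 and couple them oxidatively at their inner carbons to a rhodacyclopentadiene (trivalent rhodium), which forms C4a'–C8a' and closes the pyran as the six-membered ring fused to the metallacycle, the gem-dimethyl group of the tether favouring this closure of a 1,7-diyne. Coordination of the terminal alkyne of 23, insertion into the Rh–C bond at the methoxy-bearing carbon and reductive elimination should then form C5'–C6' and C7'–C8' and close the benzene ring in a formal [2+2+2] cycloaddition at ambient temperature, which matters because the tertiary alkynyl ether would fragment by a retro-ene path if heated. The closest known reaction type is the cationic rhodium-catalysed [2+2+2] cycloaddition of tethered diynes with monoalkynes, which accepts alkynyl ethers and ynamides as components but has not been run on a diyne whose tether starts at the alkynyl ether oxygen. No stereocentre is formed. The step needs one regiochemical outcome: the bulky SiMe3 group on the future C8' should keep the coumarinyl-bearing alkyne carbon away, so that this carbon bonds to C5' and the CH carbon to C8'. Pairing an electron-rich diyne with an electron-poor monoalkyne and adding 23 slowly should favour the cross-cycloaddition over trimerisation of 23.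

Step 12
Reactants: 24 7-(benzyloxy)-5-methoxy-3-[5-methoxy-2,2-dimethyl-8-(trimethylsilyl)chroman-6-yl]-2H-chromen-2-one
Product: 25 7-(benzyloxy)-5-methoxy-3-(5-methoxy-2,2-dimethylchroman-6-yl)-2H-chromen-2-one
Conditions: CF3CO2H, CH2Cl2, 0 °C
Reagents that add atoms: none
Why: Acid-mediated ipso-protodesilylation of an arylsilane (electrophilic aromatic substitution) should be fast because C8' is ortho to the ring oxygen and para to the C5' methoxy group, while the benzyl ether, the methyl ethers and the 2,2-dimethylchroman tolerate cold dilute acid.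

Step 13
Reactants: 25 7-(benzyloxy)-5-methoxy-3-(5-methoxy-2,2-dimethylchroman-6-yl)-2H-chromen-2-one
Product: 26 7-hydroxy-5-methoxy-3-(5-methoxy-2,2-dimethylchroman-6-yl)-2H-chromen-2-one
Conditions: H2 (1 atm), Pd/C, EtOAc, rt
Reagents that add atoms: none
Why: Catalytic hydrogenolysis of the benzyl aryl ether; the trisubstituted, conjugated C3–C4 double bond of a 3-arylcoumarin is reduced much more slowly and should survive if the reaction is stopped at full debenzylation.

**Compound list**

1 | 3-methylbutane-1,3-diol | CC(C)(O)CCO | starting material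
2 | 4-iodo-2-methylbutan-2-ol | CC(C)(O)CCI | intermediate
3 | triethyl[(4-iodo-2-methylbutan-2-yl)oxy]silane | CC[Si](CC)(CC)OC(C)(C)CCI | intermediate
4 | chloroacetaldehyde dimethyl acetal (2-chloro-1,1-dimethoxyethane) | COC(CCl)OC | starting material
5 | sodium methoxyacetylide (sodium 2-methoxyethynide) | [Na+].[C-]#COC | intermediate (not isolated)
6 | triethyl[(6-methoxy-2-methylhex-5-yn-2-yl)oxy]silane | COC#CCCC(C)(C)O[Si](CC)(CC)CC | intermediate
7 | 6-methoxy-2-methylhex-5-yn-2-ol | COC#CCCC(C)(C)O | intermediate
8 | trichloroethylene | ClC=C(Cl)Cl | starting material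
9 | potassium 6-methoxy-2-methylhex-5-yn-2-olate | COC#CCCC(C)(C)[O-].[K+] | intermediate (not isolated)
10 | dichloroacetylene | ClC#CCl | intermediate (not isolated)
11 | 5-{[(E)-1,2-dichloroethenyl]oxy}-1-methoxy-5-methylhex-1-yne | COC#CCCC(C)(C)O/C(Cl)=C\Cl | intermediate
12 | 5-[(chloroethynyl)oxy]-1-methoxy-5-methylhex-1-yne | COC#CCCC(C)(C)OC#CCl | intermediate (not isolated)
13 | lithium 2-[(6-methoxy-2-methylhex-5-yn-2-yl)oxy]ethynide | COC#CCCC(C)(C)OC#[C-].[Li+] | intermediate (not isolated)
14 | {[(6-methoxy-2-methylhex-5-yn-2-yl)oxy]ethynyl}trimethylsilane | COC#CCCC(C)(C)OC#C[Si](C)(C)C | intermediate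
15 | 2,4-dihydroxy-6-methoxybenzaldehyde | COc1cc(O)cc(O)c1C=O | starting material
16 | 4-(benzyloxy)-2-hydroxy-6-methoxybenzaldehyde | COc1cc(OCc2ccccc2)cc(O)c1C=O | intermediate
17 | ethyl (triphenylphosphoranylidene)acetate | CCOC(=O)C=P(c1ccccc1)(c1ccccc1)c1ccccc1 | starting material
18 | ethyl bromo(triphenylphosphoranylidene)acetate | CCOC(=O)C(Br)=P(c1ccccc1)(c1ccccc1)c1ccccc1 | intermediate (not isolated)
19 | ethyl (E)-3-[4-(benzyloxy)-2-hydroxy-6-methoxyphenyl]-2-bromoprop-2-enoate (the isomer that lactonises; the Z isomer interconverts with it at the reaction temperature) | CCOC(=O)/C(Br)=C\c1c(O)cc(OCc2ccccc2)cc1OC | intermediate (not isolated)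
20 | 7-(benzyloxy)-3-bromo-5-methoxy-2H-chromen-2-one | COc1cc(OCc2ccccc2)cc2oc(=O)c(Br)cc12 | intermediate
21 | ethynyltrimethylsilane | C#C[Si](C)(C)C | starting material
22 | 7-(benzyloxy)-5-methoxy-3-[(trimethylsilyl)ethynyl]-2H-chromen-2-one | COc1cc(OCc2ccccc2)cc2oc(=O)c(C#C[Si](C)(C)C)cc12 | intermediate
23 | 7-(benzyloxy)-3-ethynyl-5-methoxy-2H-chromen-2-one | C#Cc1cc2c(OC)cc(OCc3ccccc3)cc2oc1=O | intermediate
24 | 7-(benzyloxy)-5-methoxy-3-[5-methoxy-2,2-dimethyl-8-(trimethylsilyl)chroman-6-yl]-2H-chromen-2-one | O=c1oc2cc(OCc3ccccc3)cc(OC)c2cc1-c1cc([Si](C)(C)C)c2OC(C)(C)CCc2c1OC | intermediate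
25 | 7-(benzyloxy)-5-methoxy-3-(5-methoxy-2,2-dimethylchroman-6-yl)-2H-chromen-2-one | O=c1oc2cc(OCc3ccccc3)cc(OC)c2cc1-c1ccc2OC(C)(C)CCc2c1OC | intermediate
26 | 7-hydroxy-5-methoxy-3-(5-methoxy-2,2-dimethylchroman-6-yl)-2H-chromen-2-one | COc1c(-c2cc3c(OC)cc(O)cc3oc2=O)ccc2c1CCC(C)(C)O2 | target

**Step count**

Total: 13 steps. Longest linear sequence: 9 steps (steps 1–6, then 11–13); the coumarin branch (steps 7–10) joins at step 11.

**Steps most likely to fail**

Step 11 (key step). The cationic rhodium could ionise or hydrate the alkynyl ethers before oxidative cyclisation, the monoalkyne could insert in the reverse orientation, or the terminal alkyne could trimerise on its own. The fallback sets out from aldehyde 16 and returns at 25; it builds the chroman arene by classical means and closes the coumarin last. 2,4-Dihydroxyacetophenone and 3-methylbut-2-enal in hot pyridine should give 1-(5-hydroxy-2,2-dimethyl-2H-chromen-6-yl)ethan-1-one F1 by condensation and 6π-electrocyclisation at the position between the two oxygens, the chelated hydroxyl staying free. O-Methylation (Me2SO4, K2CO3, acetone, reflux) would give 1-(5-methoxy-2,2-dimethyl-2H-chromen-6-yl)ethan-1-one F2, and hydrogenation of the chromene double bond (H2, Pd/C, EtOAc) 1-(5-methoxy-2,2-dimethylchroman-6-yl)ethan-1-one F3. A Willgerodt–Kindler reaction (S8, morpholine, 130 °C) would give 2-(5-methoxy-2,2-dimethylchroman-6-yl)-1-morpholinoethane-1-thione F4, and hydrolysis (KOH, aqueous EtOH, reflux, then acid) 2-(5-methoxy-2,2-dimethylchroman-6-yl)acetic acid F5. Perkin–Oglialoro condensation of F5 with 16 (Ac2O, Et3N, 110 °C) would give 25 directly, and step 13 then follows.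

Step 5. The hindered tertiary alkoxide may add to dichloroacetylene too slowly, so that polymerisation of the chloroalkyne or base-induced isomerisation of the methoxyalkyne takes over. The fallback sets out from alcohol 7 and returns at 14; it builds the alkynyl ether carbons from a formate instead. Formylation (acetic formic anhydride, pyridine, 0 °C) would give 6-methoxy-2-methylhex-5-yn-2-yl formate F6. Dibromomethylenation of the formate carbonyl (CBr4, PPh3, CH2Cl2) would give 5-[(2,2-dibromoethenyl)oxy]-1-methoxy-5-methylhex-1-yne F7. Treatment of F7 with n-BuLi (2 equiv, THF, −78 °C) should pass through the same lithium alkynyl ether 13, and TMSCl would give 14.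

Step 8. Olefination of the hindered, electron-rich aldehyde by the deactivated bromo ylide may be sluggish, isomerisation of the acrylate may stay incomplete, and at the high temperature ring contraction to a benzofuran ester could compete. The fallback sets out from aldehyde 16 and returns at 22; it replaces the bromide by an enol triflate as the coupling handle. Condensation of 16 with N-acetylglycine (NaOAc, Ac2O, 110 °C) would give N-[7-(benzyloxy)-5-methoxy-2-oxo-2H-chromen-3-yl]acetamide F8. Hydrolysis in hot 3 M HCl/dioxane would give 7-(benzyloxy)-3-hydroxy-5-methoxy-2H-chromen-2-one F9. Triflation (Tf2O, pyridine, CH2Cl2, 0 °C) would give 7-(benzyloxy)-5-methoxy-2-oxo-2H-chromen-3-yl trifluoromethanesulfonate F10. Sonogashira coupling of F10 with 21 (Pd(PPh3)2Cl2, divalent palladium, CuI, Et3N, THF) would give 22.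

**Further compounds**

F1 | step 11 | 1-(5-hydroxy-2,2-dimethyl-2H-chromen-6-yl)ethan-1-one | CC(=O)c1ccc2OC(C)(C)C=Cc2c1O
F2 | step 11 | 1-(5-methoxy-2,2-dimethyl-2H-chromen-6-yl)ethan-1-one | CC(=O)c1ccc2OC(C)(C)C=Cc2c1OC
F3 | step 11 | 1-(5-methoxy-2,2-dimethylchroman-6-yl)ethan-1-one | CC(=O)c1ccc2OC(C)(C)CCc2c1OC
F4 | step 11 | 2-(5-methoxy-2,2-dimethylchroman-6-yl)-1-morpholinoethane-1-thione | S=C(Cc1ccc2OC(C)(C)CCc2c1OC)N1CCOCC1
F5 | step 11 | 2-(5-methoxy-2,2-dimethylchroman-6-yl)acetic acid | OC(=O)Cc1ccc2OC(C)(C)CCc2c1OC
F6 | step 5 | 6-methoxy-2-methylhex-5-yn-2-yl formate | COC#CCCC(C)(C)OC=O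
F7 | step 5 | 5-[(2,2-dibromoethenyl)oxy]-1-methoxy-5-methylhex-1-yne | COC#CCCC(C)(C)OC=C(Br)Br
F8 | step 8 | N-[7-(benzyloxy)-5-methoxy-2-oxo-2H-chromen-3-yl]acetamide | CC(=O)Nc1cc2c(OC)cc(OCc3ccccc3)cc2oc1=O
F9 | step 8 | 7-(benzyloxy)-3-hydroxy-5-methoxy-2H-chromen-2-one | Oc1cc2c(OC)cc(OCc3ccccc3)cc2oc1=O
F10 | step 8 | 7-(benzyloxy)-5-methoxy-2-oxo-2H-chromen-3-yl trifluoromethanesulfonate | O=S(=O)(Oc1cc2c(OC)cc(OCc3ccccc3)cc2oc1=O)C(F)(F)F
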